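The ochre and blue runs share the flask's 1.3 equiv of reagent in the second phase and its phase ratio; they differ in charged [substrate].

| flask | substrate | reagent in the second phase | remark | time | volume of the second phase over the first |
|---|---|---|---|---|---|
| ochre | 0.20 M | 1.3 equiv | run made earlier |  |  |
| blue | 0.30 M | 1.3 equiv | run made earlier |  |  |
| flask | 0.40 M | 1.30 equiv |  | 4.0 min | 0.50 |

| run | time / min | target / % | substrate / % |
|---|---|---|---|
| ochre | 0.667 | 34.8 | 66.0 |
| ochre | 1.33 | 51.2 | 46.5 |
| ochre | 2.00 | 62.0 | 38.7 |
| ochre | 3.00 | 66.1 | 30.5 |
| ochre | 4.00 | 72.5 | 25.4 |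
| ochre | 5.00 | 76.0 | 22.8 |
| blue | 0.250 | 18.8 | 78.8 |
| blue | 0.667 | 44.7 | 56.3 |
| blue | 1.33 | 62.2 | 38.3 |
| blue | 2.00 | 67.9 | 31.6 |
| blue | 3.00 | 76.9 | 24.5 |
| blue | 4.00 | 78.4 | 19.9 |
| blue | 5.00 | 79.2 | 18.7 |

(standard deviation of a reading: 1 percentage point)

- in the second phase: reagent in the second phase; everything else is in the first
- charges count per volume of the first phase; a concentration in a rate is the amount of a species over the volume of its own phase; every rate counts per litre of the first phase
- the earlier runs hold the two phases in the same ratio of volumes as the flask asked about

- target at 4.0 min, in percent of the substrate charged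
- part of the substrate charged that has reacted at 4.0 min

With the substrate as limiting reagent by charge, I try a second-order clock at fixed equivalents. Charged [substrate] times time gives the flask 96.0 M·s, the dose. The runs support it: at 24.0 M·s they read 38.7 % and 38.3 % of substrate, and at 36.0 M·s they read 30.5 % and 31.6 %, each with a scatter of 1 percentage point.

Now I turn the question round. A quarter of the substrate left is what the ochre run reads at 4.00 min, whose dose is 48.0 M·s. This flask has twice that. Its nearest reading is blue's last, at 90.0 M·s, slightly less than the flask's dose, with 18.7 % of substrate left. So I commit to just under 18.7 % left, or conversion just over 81.3 %.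

The forecast gives 82 % target and 84 % reacted, 2.7 points beyond that conversion: “Inhibition would leave slightly more, so I take 16%”.

The flask gives 82.2 % target and 82.7 % reacted.

    reagent in the reaction phase ⇌ reagent in the second phase, rate k1*([reagent in the reaction phase] - [reagent in the second phase]/K1) per volume of the first phase (partition coefficient = 0.620, kL = 0.0455 s⁻¹)
    substrate + reagent in the reaction phase → target (k = 0.0835 M⁻¹ s⁻¹)
    substrate → decomposition product (k = 5.65 × 10⁻⁵ s⁻¹)
    2 reagent in the reaction phase → self-condensation product (k = 0.0274 M⁻¹ s⁻¹)

At dose 96.0 M·s, the flask keeps 17 % of its substrate, less than blue's last reading. The neighbouring flask, charged at 0.16 M and stopped at the same 4.0 min, has a dose of 38.4 M·s, slightly above the 36.0 M·s where the runs read 30.5 % and 31.6 %, so I expect a little under those. It holds 29 % of its substrate, with 69.9 % target.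

The numbers in the tables were computed from invented constants; noise was put on by code.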